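## Retrosynthetic overview

1. Target ⇐ global O-debenzylation of a hepta-O-benzyl dimer carrying the ring D methyl ⇐ bromination and Suzuki methylation at C6 of ring D, the only free position left on that ring once C8 is occupied.
2. Interflavan C4–C8 bond ⇐ benzylic C4 cation of a tri-O-benzyl flavan-3,4-diol (upper unit) plus tetra-O-benzyl-(+)-catechin (chiral pool; supplies rings D, E, F and both lower stereocentres).
3. Flavan-3,4-diol ⇐ carbonyl reduction of a (2R,3R)-dihydroflavonol.
4. Key disconnection, ring C of the upper unit: the C3–O and O1–C2 bonds are made in one asymmetric operation from an achiral 2'-hydroxychalcone (phenoxide-anchored epoxidation, then 6-endo ring closure). This sets C2 and C3; C4 is later relayed from C3.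
5. Chalcone ⇐ Claisen–Schmidt condensation of two bought benzyl ethers. Ring order: A and B bought → C (step 2) → union with D/E/F of catechin.

Assumption: rings are lettered A, B, C in the upper flavan unit (benzo, catechol, pyran ring) and D, E, F in the lower unit, with the usual flavan atom numbers; the two building blocks of step 1 are bought as their benzyl ethers (both are catalogue compounds).

## Route

**Step 1**
Reactants: 1 1-[4-(benzyloxy)-2-hydroxyphenyl]ethan-1-one; 2 3,4-bis(benzyloxy)benzaldehyde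
Product: 3 (E)-1-[4-(benzyloxy)-2-hydroxyphenyl]-3-[3,4-bis(benzyloxy)phenyl]prop-2-en-1-one
Conditions: KOH (50% aq.), EtOH, rt, 36 h; then AcOH to pH 5
Reagents that add atoms: none
Why: Claisen–Schmidt aldol condensation; the chelated 2'-OH is carried as its phenoxide, benzyl ethers are inert to base, and the E-enone is the thermodynamic product (no stereocentre).

**Step 2**
Reactants: 3 (E)-1-[4-(benzyloxy)-2-hydroxyphenyl]-3-[3,4-bis(benzyloxy)phenyl]prop-2-en-1-one
Product: 5 (2R,3R)-7-(benzyloxy)-2-[3,4-bis(benzyloxy)phenyl]-3-hydroxy-2,3-dihydro-4H-chromen-4-one, via trans-(αR,βS)-chalcone epoxide 4 (not isolated)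
Conditions: La(OiPr)3 (10 mol %), (S)-BINOL ((S)-1,1'-bi-2-naphthol, 10 mol %), Ph3As=O (10 mol %), tBuOOH (1.5 equiv, decane), 4 Å MS, THF, 0 °C → rt; then pyridinium p-toluenesulfonate (5 mol %), rt
Reagents that add atoms: tert-butyl hydroperoxide, CC(C)(C)OO
Why: Proposed new method: the acidic 2'-OH of 3 exchanges onto the lanthanum–binaphtholate centre, so the substrate is held as a six-membered phenoxide/carbonyl chelate; this restores the enone electrophilicity that a free phenoxide would quench and fixes the enone against the binaphthyl wall. The lanthanum-bound tert-butylperoxide then adds to Cβ on one face and the lanthanum enolate closes to the trans-(αR,βS)-epoxide 4 (C3–O set). The released ortho-phenol opens 4 in the 6-endo mode at the para-benzyloxy-stabilised benzylic carbon with inversion (O1–C2 set), giving the 2,3-trans (2R,3R) ring C. The closest known reactions are the La–BINOL–Ph3As=O/tBuOOH epoxidation of O-protected chalcones, the racemic Algar–Flynn–Oyamada reaction, and the acid-triggered cyclisation of 2'-O-protected chalcone epoxides to dihydroflavonols. What is new is the use of the unprotected phenol as an anchor and the one-flask epoxidation/cycloetherification stopped at the dihydroflavonol. (S)-BINOL is chosen because, as far as I recall, it gives the (αR,βS)-epoxide with chalcone itself; the sense must be confirmed by circular dichroism of 5, and the antipodal ligand used if anchoring reverses it.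

**Step 3**
Reactants: 5 (2R,3R)-7-(benzyloxy)-2-[3,4-bis(benzyloxy)phenyl]-3-hydroxy-2,3-dihydro-4H-chromen-4-one
Product: 6 (2R,3S,4R)-7-(benzyloxy)-2-[3,4-bis(benzyloxy)phenyl]-3,4-dihydro-2H-chromene-3,4-diol
Conditions: NaBH4 (1.5 equiv), THF/MeOH 1:1, 0 °C
Reagents that add atoms: none
Why: Borohydride 1,2-reduction of the aryl ketone, which for 2,3-trans-dihydroflavonols gives mainly the 3,4-trans (4R) diol; C2 and C3 are untouched (the descriptor at C3 changes from R to S only because the priority of C4 changes), and any 4-epimer converges in step 5 because C4 is ionised there.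

**Step 4**
Reactants: 7 (+)-catechin, (2R,3S)-2-(3,4-dihydroxyphenyl)-3,4-dihydro-2H-chromene-3,5,7-triol
Product: 8 (2R,3S)-5,7-bis(benzyloxy)-2-[3,4-bis(benzyloxy)phenyl]-3,4-dihydro-2H-chromen-3-ol
Conditions: BnBr (4.4 equiv), K2CO3 (5 equiv), DMF, N2, 0 °C → rt
Reagents that add atoms: benzyl bromide, BrCc1ccccc1
Why: Williamson etherification; carbonate deprotonates only the four phenols, so the secondary 3-OH stays free and the two stereocentres of the chiral pool are not touched.

**Step 5**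
Reactants: 6 (2R,3S,4R)-7-(benzyloxy)-2-[3,4-bis(benzyloxy)phenyl]-3,4-dihydro-2H-chromene-3,4-diol; 8 (2R,3S)-5,7-bis(benzyloxy)-2-[3,4-bis(benzyloxy)phenyl]-3,4-dihydro-2H-chromen-3-ol
Product: 9 (2R,3S,4S)-7-(benzyloxy)-2-[3,4-bis(benzyloxy)phenyl]-4-[(2R,3S)-5,7-bis(benzyloxy)-2-[3,4-bis(benzyloxy)phenyl]-3-hydroxy-3,4-dihydro-2H-chromen-8-yl]-3,4-dihydro-2H-chromen-3-ol
Conditions: 8 (3 equiv), BF3·OEt2 (0.3 equiv), 4 Å MS, CH2Cl2, −40 → 0 °C
Reagents that add atoms: none
Why: SN1 Friedel–Crafts alkylation (the biomimetic proanthocyanidin coupling): the Lewis acid ionises the 2,4-dioxygenated benzylic 4-OH, the trialkoxy ring D of 8 attacks through C8 (the position benzylated catechins use as nucleophiles), and it enters from the α face anti to the complexed 3-oxygen, which gives the 3,4-trans (4S) centre; excess 8 suppresses self-condensation through ring A.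

**Step 6**
Reactants: 9 hepta-O-benzyl fisetinidol-(4α→8)-catechin (full name in step 5)
Product: 10 (2R,3S,4S)-7-(benzyloxy)-2-[3,4-bis(benzyloxy)phenyl]-4-[(2R,3S)-5,7-bis(benzyloxy)-2-[3,4-bis(benzyloxy)phenyl]-6-bromo-3-hydroxy-3,4-dihydro-2H-chromen-8-yl]-3,4-dihydro-2H-chromen-3-ol
Conditions: N-bromosuccinimide (1.05 equiv), CH2Cl2, −78 → −30 °C, dark
Reagents that add atoms: N-bromosuccinimide, O=C1CCC(=O)N1Br
Why: Electrophilic aromatic bromination; C6 of ring D is the only unsubstituted carbon of the trialkoxy (phloroglucinol-type) ring, which is far more electron-rich than the dialkoxy rings A, B and E, and no stereocentre is involved.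

**Step 7**
Reactants: 10 ring D 6-bromo derivative of 9 (full name in step 6)
Product: 11 (2R,3S,4S)-7-(benzyloxy)-2-[3,4-bis(benzyloxy)phenyl]-4-[(2R,3S)-5,7-bis(benzyloxy)-2-[3,4-bis(benzyloxy)phenyl]-3-hydroxy-6-methyl-3,4-dihydro-2H-chromen-8-yl]-3,4-dihydro-2H-chromen-3-ol
Conditions: MeB(OH)2 (3 equiv), Pd(OAc)2 (5 mol %), SPhos (2-dicyclohexylphosphino-2',6'-dimethoxybiphenyl, 10 mol %), K3PO4 (3 equiv), toluene/H2O 10:1, 90 °C
Reagents that add atoms: methylboronic acid, CB(O)O
Why: Suzuki–Miyaura methylation; the bulky electron-rich biarylphosphine couples di-ortho-alkoxy aryl bromides, the free secondary alcohols and benzyl ethers are tolerated, and the stereocentres are not epimerisable while the phenols are capped.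

**Step 8**
Reactants: 11 ring D 6-methyl hepta-O-benzyl dimer (full name in step 7)
Product: 12 (2R,3S,4S)-2-(3,4-dihydroxyphenyl)-4-[(2R,3S)-2-(3,4-dihydroxyphenyl)-3,5,7-trihydroxy-6-methyl-3,4-dihydro-2H-chromen-8-yl]-3,4-dihydro-2H-chromene-3,7-diol
Conditions: H2 (1 atm), Pd(OH)2/C, THF/MeOH 1:1, rt
Reagents that add atoms: none
Why: Hydrogenolysis of the seven benzyl ethers; at room temperature and 1 atm the diarylmethine C4–C8 bond, the two O1–C2 ring bonds and the aryl methyl are retained, as is usual in proanthocyanidin end-games.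

## Compound list

1 | 1-[4-(benzyloxy)-2-hydroxyphenyl]ethan-1-one | CC(=O)c1ccc(OCc2ccccc2)cc1O | starting material
2 | 3,4-bis(benzyloxy)benzaldehyde | O=Cc1ccc(OCc2ccccc2)c(OCc2ccccc2)c1 | starting material
3 | (E)-1-[4-(benzyloxy)-2-hydroxyphenyl]-3-[3,4-bis(benzyloxy)phenyl]prop-2-en-1-one | O=C(/C=C/c1ccc(OCc2ccccc2)c(OCc2ccccc2)c1)c1ccc(OCc2ccccc2)cc1O | intermediate
4 | [(2R,3S)-3-[3,4-bis(benzyloxy)phenyl]oxiran-2-yl][4-(benzyloxy)-2-hydroxyphenyl]methanone (trans-(αR,βS)-chalcone epoxide) | O=C(c1ccc(OCc2ccccc2)cc1O)[C@@H]1O[C@H]1c1ccc(OCc2ccccc2)c(OCc2ccccc2)c1 | intermediate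
5 | (2R,3R)-7-(benzyloxy)-2-[3,4-bis(benzyloxy)phenyl]-3-hydroxy-2,3-dihydro-4H-chromen-4-one (2,3-trans) | O=C1c2ccc(OCc3ccccc3)cc2O[C@H](c2ccc(OCc3ccccc3)c(OCc3ccccc3)c2)[C@H]1O | intermediate
6 | (2R,3S,4R)-7-(benzyloxy)-2-[3,4-bis(benzyloxy)phenyl]-3,4-dihydro-2H-chromene-3,4-diol (2,3-trans-3,4-trans) | O[C@@H]1c2ccc(OCc3ccccc3)cc2O[C@H](c2ccc(OCc3ccccc3)c(OCc3ccccc3)c2)[C@H]1O | intermediate
7 | (+)-catechin, (2R,3S)-2-(3,4-dihydroxyphenyl)-3,4-dihydro-2H-chromene-3,5,7-triol | Oc1cc(O)c2c(c1)O[C@H](c1ccc(O)c(O)c1)[C@@H](O)C2 | starting material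
8 | (2R,3S)-5,7-bis(benzyloxy)-2-[3,4-bis(benzyloxy)phenyl]-3,4-dihydro-2H-chromen-3-ol | c1ccccc1COc1cc(OCc2ccccc2)c2c(c1)O[C@H](c1ccc(OCc3ccccc3)c(OCc3ccccc3)c1)[C@@H](O)C2 | intermediate
9 | (2R,3S,4S)-7-(benzyloxy)-2-[3,4-bis(benzyloxy)phenyl]-4-[(2R,3S)-5,7-bis(benzyloxy)-2-[3,4-bis(benzyloxy)phenyl]-3-hydroxy-3,4-dihydro-2H-chromen-8-yl]-3,4-dihydro-2H-chromen-3-ol | c1c(OCc5ccccc5)c2c(c([C@@H]3c4ccc(OCc5ccccc5)cc4O[C@H](c4ccc(OCc5ccccc5)c(OCc5ccccc5)c4)[C@H]3O)c1OCc1ccccc1)O[C@H](c1ccc(OCc3ccccc3)c(OCc3ccccc3)c1)[C@@H](O)C2 | intermediate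
10 | ring D 6-bromo derivative of 9 (same configuration) | Brc1c(OCc5ccccc5)c2c(c([C@@H]3c4ccc(OCc5ccccc5)cc4O[C@H](c4ccc(OCc5ccccc5)c(OCc5ccccc5)c4)[C@H]3O)c1OCc1ccccc1)O[C@H](c1ccc(OCc3ccccc3)c(OCc3ccccc3)c1)[C@@H](O)C2 | intermediate
11 | ring D 6-methyl derivative of 9 (same configuration) | Cc1c(OCc5ccccc5)c2c(c([C@@H]3c4ccc(OCc5ccccc5)cc4O[C@H](c4ccc(OCc5ccccc5)c(OCc5ccccc5)c4)[C@H]3O)c1OCc1ccccc1)O[C@H](c1ccc(OCc3ccccc3)c(OCc3ccccc3)c1)[C@@H](O)C2 | intermediate
12 | (2R,3S,4S)-2-(3,4-dihydroxyphenyl)-4-[(2R,3S)-2-(3,4-dihydroxyphenyl)-3,5,7-trihydroxy-6-methyl-3,4-dihydro-2H-chromen-8-yl]-3,4-dihydro-2H-chromene-3,7-diol | Cc1c(O)c2c(c([C@@H]3c4ccc(O)cc4O[C@H](c4ccc(O)c(O)c4)[C@H]3O)c1O)O[C@H](c1ccc(O)c(O)c1)[C@@H](O)C2 | target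

## Step count and risks

Total steps: 8. Longest linear sequence: 7 (steps 1, 2, 3, 5, 6, 7, 8); step 4 is a one-step side branch.

**Step 2 (proposed new step).** The substrate phenol, used in large excess over lanthanum, may displace the binaphtholate and open a racemic background path. The epoxide 4 may also rearrange by acyl migration, or open in the 5-exo mode towards an aurone. If the ring closure drifts towards SN1, some cis isomer could form and erode the enantiomeric purity after C3 epimerisation.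

Fallback with known chemistry, setting out from 3 and returning at 5: the 2'-OH is capped with chloromethyl methyl ether (NaH, DMF) to give the methoxymethyl ether (E)-1-[4-(benzyloxy)-2-(methoxymethoxy)phenyl]-3-[3,4-bis(benzyloxy)phenyl]prop-2-en-1-one F1. Juliá–Colonna epoxidation (poly-L-leucine, urea–H2O2, 1,8-diazabicyclo[5.4.0]undec-7-ene, THF) gives the trans-(αR,βS)-epoxide of that ether F2. Methanolic HCl (rt to 45 °C) then removes the acetal, and the freed phenol closes ring C with inversion at the benzylic carbon to give 5.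

**Step 5.** A cation lacking a 5-oxygen shows only moderate facial bias, so a 4β (3,4-cis) diastereomer must be separated. Ring A of a second molecule of 6 can also compete as a nucleophile.

Fallback, setting out from 6 and returning at 9: acetylation (Ac2O, pyridine, 4-(dimethylamino)pyridine) gives the 3,4-di-O-acetate of 6 F3. Ionisation with Me3SiOSO2CF3 (1 equiv, CH2Cl2, −78 °C) in the presence of 8 (3 equiv) lets the 3-acetoxy group bridge C4 on the β face as a dioxolanylium ion. The arene can then enter only from the α face, giving the upper-unit 3-O-acetate of 9 F4. K2CO3 in MeOH/THF removes the acetate and gives 9.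

**Step 6.** Bromination could also occur at C6 or C8 of the dialkoxy ring A, or go twice. The hindered bromide may then partly protodebrominate in step 7.

Fallback, setting out from 9 and returning at 12: a weaker and therefore more site-selective electrophile is used. Dimethylmethylideneammonium iodide in MeCN at 60 °C (Mannich aminomethylation) gives the ring D 6-(dimethylaminomethyl) derivative of 9 F5. Hydrogenolysis (H2, 3 atm, Pd(OH)2/C, THF/MeOH/AcOH, 40 °C) then cleaves the seven benzyl ethers and the benzylic C–N bond in one operation, the latter through the ortho-quinone methide of the freed phloroglucinol ring, and gives 12 directly, bypassing 10 and 11.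

## Further compounds

F1 | step 2 | (E)-1-[4-(benzyloxy)-2-(methoxymethoxy)phenyl]-3-[3,4-bis(benzyloxy)phenyl]prop-2-en-1-one | COCOc1cc(OCc2ccccc2)ccc1C(=O)/C=C/c1ccc(OCc2ccccc2)c(OCc2ccccc2)c1
F2 | step 2 | [(2R,3S)-3-[3,4-bis(benzyloxy)phenyl]oxiran-2-yl][4-(benzyloxy)-2-(methoxymethoxy)phenyl]methanone | COCOc1cc(OCc2ccccc2)ccc1C(=O)[C@@H]1O[C@H]1c1ccc(OCc2ccccc2)c(OCc2ccccc2)c1
F3 | step 5 | 3,4-di-O-acetate of 6 (2,3-trans-3,4-trans, spatial arrangement as in 6) | CC(=O)O[C@@H]1c2ccc(OCc3ccccc3)cc2O[C@H](c2ccc(OCc3ccccc3)c(OCc3ccccc3)c2)[C@H]1OC(C)=O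
F4 | step 5 | upper-unit 3-O-acetate of 9 (configuration as in 9) | c1c(OCc5ccccc5)c2c(c([C@@H]3c4ccc(OCc5ccccc5)cc4O[C@H](c4ccc(OCc5ccccc5)c(OCc5ccccc5)c4)[C@H]3OC(C)=O)c1OCc1ccccc1)O[C@H](c1ccc(OCc3ccccc3)c(OCc3ccccc3)c1)[C@@H](O)C2
F5 | step 6 | ring D 6-(dimethylaminomethyl) derivative of 9 (configuration as in 9) | CN(C)Cc1c(OCc5ccccc5)c2c(c([C@@H]3c4ccc(OCc5ccccc5)cc4O[C@H](c4ccc(OCc5ccccc5)c(OCc5ccccc5)c4)[C@H]3O)c1OCc1ccccc1)O[C@H](c1ccc(OCc3ccccc3)c(OCc3ccccc3)c1)[C@@H](O)C2
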